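**Retrosynthetic overview**
- The syn-3,5-diol comes from C3–H formation: hydride reduction of a (5R)-β-boryloxy ketone boron chelate, in the same pot in which the chelate is made.
- Key bond C5–O: enantioselective conjugate hydration of the (E)-1,7-diarylhept-4-en-3-one, with a borinic acid as hydroxide donor under cinchona primary-amine iminium catalysis (new reaction).
- Enone C4=C5: amine-catalysed aldol condensation of zingerone with 3-(4-hydroxy-3,5-dimethoxyphenyl)propanal.
- Aldehyde: from 4-allyl-2,6-dimethoxyphenol by anti-Markovnikov hydroboration–oxidation, then alcohol oxidation.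
- Rings: none is formed; both arenes are purchased and the phenols stay unprotected throughout.

Assumption: chain carbons are numbered C1 (on the 4-hydroxy-3-methoxyphenyl ring) to C7 (on the 4-hydroxy-3,5-dimethoxyphenyl ring), so the target is (3S,5R), the syn-diol; the facial sense of 9-amino-9-deoxy-epi-quinine is taken by analogy with its known O-nucleophile additions to (E)-alkyl enones (oxygen to the Re face of C5, giving 5R), and if it proves opposite, the quinidine-derived pseudoenantiomer replaces it with no other change.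

**Step 1**
Reactants: 1 4-allyl-2,6-dimethoxyphenol (methoxyeugenol)
Product: 3 3-(4-hydroxy-3,5-dimethoxyphenyl)propan-1-ol, via bis(9-BBN) adduct 2 (not isolated)
Conditions: 9-BBN (2.2 equiv), THF, 0 °C → rt; then NaBO3·4H2O, H2O, rt
Reagents that add atoms: 9-BBN, [H]B1C2CCCC1CCC2; sodium perborate (NaBO3·4H2O), [Na+].[Na+].O[B-]1(O)OO[B-](O)(O)OO1
Why: Hydroboration–oxidation: 9-BBN places boron on the terminal allyl carbon (anti-Markovnikov) while a second equivalent borylates the phenol O–H to give 2, and perborate then oxidises the C–B bond to the primary alcohol and frees the phenol without strongly alkaline peroxide; the boron framework stays only in 2, and no stereocentre is formed.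

**Step 2**
Reactants: 3 3-(4-hydroxy-3,5-dimethoxyphenyl)propan-1-ol
Product: 4 3-(4-hydroxy-3,5-dimethoxyphenyl)propanal
Conditions: SO3·pyridine (3 equiv), DMSO, iPr2NEt, CH2Cl2, 0 °C; aq NaHCO3 work-up
Reagents that add atoms: none
Why: Parikh–Doering (activated-DMSO) oxidation stops at the aldehyde and avoids hypervalent-iodine, oxoammonium and metal-oxo oxidants that would oxidise the 2,6-dimethoxyphenol; no stereocentre is formed.

**Step 3**
Reactants: 4 3-(4-hydroxy-3,5-dimethoxyphenyl)propanal; 5 zingerone (2 equiv; excess recovered)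
Product: 6 (E)-1-(4-hydroxy-3-methoxyphenyl)-7-(4-hydroxy-3,5-dimethoxyphenyl)hept-4-en-3-one
Conditions: pyrrolidine (30 mol%), AcOH (30 mol%), THF, rt, slow addition of 4
Reagents that add atoms: none
Why: Amine-catalysed cross-aldol condensation: the pyrrolidine enamine of 5 forms on the less substituted methyl side and adds to the aldehyde (as its iminium), and Mannich-type loss of the amine gives the conjugated E-enone; excess 5 and slow addition of 4 suppress aldehyde self-condensation, all intermediates are catalyst-bound, the phenols are inert, and no stereocentre is formed.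

**Step 4**
Reactants: 6 (E)-1-(4-hydroxy-3-methoxyphenyl)-7-(4-hydroxy-3,5-dimethoxyphenyl)hept-4-en-3-one
Product: 9 (3S,5R)-1-(4-hydroxy-3-methoxyphenyl)-7-(4-hydroxy-3,5-dimethoxyphenyl)heptane-3,5-diol, via boron-chelated β-boryloxy ketone 7 (not isolated), via cyclic sodium diphenylborate 8 (not isolated)
Conditions: (Ph2B)2O (1.5 equiv), H2O (1.5 equiv), 9-amino-9-deoxy-epi-quinine (10 mol%), toluene/THF (1 M), rt; then THF/MeOH 4:1, NaBH4, −78 °C; AcOH; ethanolamine, Et2O (2-aminoethyl diphenylborinate filtered off)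
Reagents that add atoms: diphenylborinic anhydride, c1ccccc1B(c1ccccc1)OB(c1ccccc1)c1ccccc1; water, O; sodium borohydride, [Na+].[BH4-]
Why: Proposed new method: intermolecular enantioselective "borinate oxa-Michael" (formal conjugate hydration) with in-flask chelate reduction — the anhydride and water give Ph2BOH in the flask; the catalyst's primary amine converts 6 into its iminium ion; Ph2BOH (pKa about 6) acts as acid co-catalyst and, as the tetracoordinate hydroxyborinate ion-paired with the protonated quinuclidine, transfers a boron-bound oxygen to the Re face of C5 (sets 5R); enamine hydrolysis releases the β-O–BPh2 ketone, which closes to the six-membered O–B←O=C chelate 7 (a sink that blocks retro-Michael and retro-aldol); NaBH4 then attacks the half-chair chelate axially to set C3 syn to C5 (3S) and gives borate 8, as in a Narasaka–Prasad reduction with the boron already in place, and AcOH/ethanolamine strip the boron to free 9; the closest known reaction types are the intramolecular boronic acid hemiester oxa-Michael of hydroxy enones under chiral amine catalysis, cinchona primary-amine-catalysed additions of H2O2 and oximes to enones, and borinic acid activation of OH nucleophiles.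

**Compound list**
1 | 4-allyl-2,6-dimethoxyphenol | C=CCc1cc(OC)c(O)c(OC)c1 | starting material
2 | 9-[3-(4-{[9-borabicyclo[3.3.1]nonan-9-yl]oxy}-3,5-dimethoxyphenyl)propyl]-9-borabicyclo[3.3.1]nonane | COc1cc(CCCB2C3CCCC2CCC3)cc(OC)c1OB1C2CCCC1CCC2 | intermediate (not isolated)
3 | 3-(4-hydroxy-3,5-dimethoxyphenyl)propan-1-ol | OCCCc1cc(OC)c(O)c(OC)c1 | intermediate
4 | 3-(4-hydroxy-3,5-dimethoxyphenyl)propanal | O=CCCc1cc(OC)c(O)c(OC)c1 | intermediate
5 | zingerone; 4-(4-hydroxy-3-methoxyphenyl)butan-2-one | CC(=O)CCc1ccc(O)c(OC)c1 | starting material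
6 | (E)-1-(4-hydroxy-3-methoxyphenyl)-7-(4-hydroxy-3,5-dimethoxyphenyl)hept-4-en-3-one | COc1cc(CCC(=O)/C=C/CCc2cc(OC)c(O)c(OC)c2)ccc1O | intermediate
7 | (5R)-5-(diphenylboranyloxy)-1-(4-hydroxy-3-methoxyphenyl)-7-(4-hydroxy-3,5-dimethoxyphenyl)heptan-3-one (boron chelated by the ketone O; drawn open) | COc1cc(CCC(=O)C[C@H](OB(c2ccccc2)c2ccccc2)CCc2cc(OC)c(O)c(OC)c2)ccc1O | intermediate (not isolated)
8 | sodium (4S,6R)-4-[2-(4-hydroxy-3-methoxyphenyl)ethyl]-6-[2-(4-hydroxy-3,5-dimethoxyphenyl)ethyl]-2,2-diphenyl-1,3,2-dioxaborinan-2-uide | [Na+].COc1cc(CC[C@H]2C[C@@H](CCc3cc(OC)c(O)c(OC)c3)O[B-](c3ccccc3)(c3ccccc3)O2)ccc1O | intermediate (not isolated)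
9 | (3S,5R)-1-(4-hydroxy-3-methoxyphenyl)-7-(4-hydroxy-3,5-dimethoxyphenyl)heptane-3,5-diol | COc1cc(CC[C@H](O)C[C@H](O)CCc2cc(OC)c(O)c(OC)c2)ccc1O | target

**Step count**
Total steps: 4. Longest linear sequence: 4 (1 → 3 → 4 → 6 → 9).

**Three steps most likely to fail**

Step 4 (the new reaction). The risks are reversible binding of the borinic acid to the catalyst amines, slow intermolecular B–OH transfer, competing phenol addition, and an unproven facial sense. The fallback uses known chemistry, sets out from 6 and comes back at 9. Enone 6 is hydroperoxidised with 50% aqueous H2O2 and 9-amino-9-deoxy-epi-quinine bis(trichloroacetate) (10 mol%) in dioxane at 30 °C to give the cyclic peroxyhemiketal (5R)-5-[2-(4-hydroxy-3,5-dimethoxyphenyl)ethyl]-3-[2-(4-hydroxy-3-methoxyphenyl)ethyl]-1,2-dioxolan-3-ol F1. Its O–O bond is reduced with P(OEt)3 to the aldol-type (5R)-5-hydroxy-1-(4-hydroxy-3-methoxyphenyl)-7-(4-hydroxy-3,5-dimethoxyphenyl)heptan-3-one F2. F2 is reduced syn-selectively with Et2BOMe/NaBH4 in THF/MeOH at −78 °C (Narasaka–Prasad) to give 9.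

Step 3 (aldol condensation). The risks are self-condensation of the enolisable aldehyde 4 and Michael addition to the product. The fallback sets out from 4 and 5 and comes back at 6. Zingerone 5 is converted with LDA (2.1 equiv, THF, −78 °C) into its phenoxide/kinetic methyl-side enolate dianion. Aldehyde 4, whose phenol has first been deprotonated with LiHMDS (1.0 equiv, −78 °C), is added to give the racemic aldol 5-hydroxy-1-(4-hydroxy-3-methoxyphenyl)-7-(4-hydroxy-3,5-dimethoxyphenyl)heptan-3-one F3. F3 is dehydrated with catalytic p-TsOH in toluene at 70 °C to give 6.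

Step 2 (alcohol oxidation beside a free, electron-rich phenol). The risks are sulfation or O-sulfonium chemistry at the phenol. The fallback sets out from 3 and comes back at 4. The phenol alone is benzylated (BnBr, K2CO3, acetone, reflux) to give 3-(4-benzyloxy-3,5-dimethoxyphenyl)propan-1-ol F4. Dess–Martin periodinane (CH2Cl2, NaHCO3) oxidises it to 3-(4-benzyloxy-3,5-dimethoxyphenyl)propanal F5. Brief hydrogenolysis (H2 1 atm, Pd/C, EtOAc, rt, monitored) removes the benzyl group to give 4.

**Further compounds**
F1 | step 4 | (5R)-5-[2-(4-hydroxy-3,5-dimethoxyphenyl)ethyl]-3-[2-(4-hydroxy-3-methoxyphenyl)ethyl]-1,2-dioxolan-3-ol (hemiketal carbon unassigned) | COc1cc(CCC2(O)C[C@@H](CCc3cc(OC)c(O)c(OC)c3)OO2)ccc1O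
F2 | step 4 | (5R)-5-hydroxy-1-(4-hydroxy-3-methoxyphenyl)-7-(4-hydroxy-3,5-dimethoxyphenyl)heptan-3-one | COc1cc(CCC(=O)C[C@H](O)CCc2cc(OC)c(O)c(OC)c2)ccc1O
F3 | step 3 | racemic 5-hydroxy-1-(4-hydroxy-3-methoxyphenyl)-7-(4-hydroxy-3,5-dimethoxyphenyl)heptan-3-one | COc1cc(CCC(=O)CC(O)CCc2cc(OC)c(O)c(OC)c2)ccc1O
F4 | step 2 | 3-(4-benzyloxy-3,5-dimethoxyphenyl)propan-1-ol | OCCCc1cc(OC)c(OCc2ccccc2)c(OC)c1
F5 | step 2 | 3-(4-benzyloxy-3,5-dimethoxyphenyl)propanal | O=CCCc1cc(OC)c(OCc2ccccc2)c(OC)c1
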